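The runs are simulated for an exercise; noise was put on by code.

A ratio runs through these flasks: of the coupling partner molecules that disappear, how many end in left-handed product and how many are wasted?

all flasks: left-handed substrate 0.13 M; right-handed substrate 0.13 M

| charge | coupling partner | catalyst | temperature | remark | time |
|---|---|---|---|---|---|
| dusk | 0.52 M | 6.8 mM | 65 °C | run made earlier |  |
| noon | 0.52 M | 16 mM | 85 °C | run made earlier |  |
| midnight | 0.19 M | 4.9 mM | 65 °C | run made earlier |  |
| alder | 0.520 M | 10 mM | 100 °C |  | 8.0 min |
| maple | 0.520 M | 4.9 mM | 100 °C |  | 8.0 min |
| larch | 0.120 M | 4.9 mM | 100 °C |  | 8.0 min |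
| birch | 0.400 M | 4.9 mM | 70 °C |  | 8.0 min |

| run | time / min | left-handed product / % |
|---|---|---|
| dusk | 2.00 | 18.4 |
| dusk | 5.00 | 34.2 |
| dusk | 8.00 | 43.6 |
| dusk | 15.0 | 62.2 |
| dusk | 25.0 | 73.6 |
| dusk | 30.0 | 77.5 |
| noon | 2.00 | 60.4 |
| noon | 3.00 | 68.7 |
| noon | 5.00 | 80.9 |
| noon | 6.00 | 82.7 |
| noon | 8.00 | 86.6 |
| noon | 10.0 | 89.2 |
| noon | 12.0 | 91.4 |
| midnight | 6.00 | 12.0 |
| midnight | 15.0 | 22.4 |
| midnight | 30.0 | 34.0 |

(standard deviation of a reading: 1 percentage point)

- catalyst is single-handed; left-handed substrate and right-handed substrate are mirror images of each other, charged as a racemate, each of them at the stated concentration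
- the earlier runs were read with a standard deviation of 1 percentage point

- all flasks from highest to lowest amount of left-handed product, in percent of the left-handed substrate and right-handed substrate together charged, at 8.0 min (alder / maple / larch / birch)
- the same order at 1.0 h (alder / maple / larch / birch)
- the amount of left-handed product, in percent of the left-handed substrate and right-handed substrate together charged of the flask you put first, at 8.0 min
- the amount of left-handed product, in percent of the left-handed substrate and right-handed substrate together charged of the flask you put last, at 8.0 min

The catalyst is single-handed and the substrates are charged as a racemate, yet the noon run reads 91.4 %, above the 50.0 % that the left-handed substrate could supply by itself. So I take the right-handed substrate to feed the left-handed one, and I keep the two equal.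

But the noon run also slows, so I follow one partner molecule to a fork: it couples, at a rate proportional to catalyst times left-handed substrate, or it is wasted at a rate of its own. Summed over a run, this fork gives a bill: partner spent = 2 × (left-handed substrate used + level × ln(left-handed substrate charged / left-handed substrate remaining)).

I treat the last noon reading as that run's end and assume its partner is spent. This gives a reading of 0.0575 M for the even-odds level, the left-handed substrate concentration at which both branches are equally likely, at 16 mM of catalyst. In this reckoning, at a fixed temperature, the level falls in inverse proportion to the catalyst.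

Carrying it unchanged to 100 °C is my guess. With 4.9 mM of catalyst, the level in larch is 0.188 M, so a partner molecule in larch at the start couples with a chance of 40.9 %. Holding the substrate at its charge and counting the whole partner charge as spent, I reckon 18.9 % for larch. For alder the level is 0.0921 M, and two rounds of the bill, again with the whole partner charge counted as spent, give 82.7 %. I rank alder first, then maple, birch and larch; birch's place at 1.0 h is my weak point.

The forecast gives my order, alder > maple > birch > larch, but with 78 % and 23 % in place of my two numbers, then birch > alder > maple > larch, and it says of the noon slowdown “I read that as catalyst dying”.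

The flasks give alder > maple > birch > larch at 8.00 min, with alder at 72.2 % and larch at 14.6 %, and alder > birch > maple > larch at 60.0 min, by these steps:

    coupling partner + catalyst + left-handed substrate → catalyst + left-handed product (k = 6.30 M⁻² s⁻¹, Ea = 55.0 kJ mol⁻¹)
    coupling partner + catalyst + right-handed substrate → catalyst + right-handed product (k = 0.0440 M⁻² s⁻¹, Ea = 77.0 kJ mol⁻¹)
    left-handed substrate ⇌ right-handed substrate (k = 0.820 s⁻¹, Ea = 78.0 kJ mol⁻¹)
    coupling partner → decomposed reagent (k = 0.00780 s⁻¹, Ea = 95.0 kJ mol⁻¹)
    coupling partner ⇌ dormant form (K = 0.350, k = 0.0530 s⁻¹, Ea = 102 kJ mol⁻¹, ΔH = 18.0 kJ mol⁻¹)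
    (constants at 100 °C)

In larch at 8.00 min, 1.3 % of the coupling partner stands against 85 % of the left-handed substrate, and the partner, the limiting reagent, is the first to run out. The even-odds level from noon, scaled to the same catalyst, puts a neighbour of larch charged with 0.048 M of partner at 7.55 % of left-handed product, and at 8.00 min that flask holds 6.03 %.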